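Prostanoid numbering is used (ester carbon = C1, ring = C8–C12). The route rests on disconnecting the C8–C12 bond of the only ring. A cyclopent-2-enone with its ketone at C9, chlorine on C10 and a tertiary oxygen on C12 is the retron of the dearomatising oxa-Piancatelli rearrangement. In one operation a flat, achiral 3-chloro-5-octenylfurfuryl alcohol takes up water at its alkyl-bearing furan carbon, opens, and recloses by 4π-conrotatory electrocyclisation inside the ion pair of a chiral Brønsted acid. Ring, C9 ketone, C10 chloroalkene and C12 stereocentre arise together. Aldol addition of a (Z)-enal at C8 and acetylation with elimination complete the target.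

Key step: step 5

Assumption: the (R)-configured acid of step 5 is taken to give (S)-12. Both antipodes of the acid are available, so the other one is used if the sense of induction is the opposite.

Step 1
Reactants: 1 3-bromofuran
Product: 3 3-chlorofuran, via 3-lithiofuran 2 (not isolated)
Conditions: n-BuLi (1.05 equiv), Et2O, −78 °C; then C2Cl6, −78 °C to 0 °C; distillation
Reagents that add atoms: hexachloroethane, ClC(Cl)(Cl)C(Cl)(Cl)Cl
Why: Bromine–lithium exchange followed by electrophilic chlorination should replace Br by Cl at the same carbon, because 3-lithiofuran 2 keeps its position below −40 °C, which places the halogen on the furan carbon that becomes C10.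

Step 2
Reactants: 3 3-chlorofuran
Product: 5 (3-chlorofuran-2-yl)methanol, via 3-chloro-2-lithiofuran 4 (not isolated)
Conditions: LiN(iPr)2 (LDA, 1.05 equiv), THF, −78 °C; HCHO gas (cracked paraformaldehyde), −78 °C to rt; H2O
Reagents that add atoms: formaldehyde, C=O
Why: Directed ortho-lithiation and hydroxymethylation: the C2–H flanked by the ring oxygen and the chlorine is the most acidic proton of 3, so LDA should metalate only there and formaldehyde then installs the carbinol carbon that becomes C8.

Step 3
Reactants: 6 (Z)-oct-2-en-1-ol
Product: 7 (Z)-1-bromooct-2-ene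
Conditions: CBr4, PPh3, CH2Cl2, 0 °C
Reagents that add atoms: carbon tetrabromide, BrC(Br)(Br)Br
Why: Appel reaction, an SN2 displacement on the oxyphosphonium salt under neutral conditions, which should keep the Z geometry and avoid allylic transposition.

Step 4
Reactants: 5 (3-chlorofuran-2-yl)methanol; 7 (Z)-1-bromooct-2-ene
Product: 9 {3-chloro-5-[(Z)-oct-2-en-1-yl]furan-2-yl}methanol, via dilithio derivative 8 (not isolated)
Conditions: n-BuLi (2.0 equiv), THF, −78 °C to 0 °C; then 7 (1.0 equiv), −78 °C to 0 °C; H2O
Reagents that add atoms: none
Why: Alkoxide formation and α-lithiation of the furan at its only free α-position give 8, whose carbanion should alkylate the primary allylic bromide by direct SN2 faster than the lithium alkoxide does, so the skipped (Z)-octenyl chain is attached last and sees no further strong base.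

Step 5
Reactants: 9 {3-chloro-5-[(Z)-oct-2-en-1-yl]furan-2-yl}methanol
Product: 12 (S)-2-chloro-4-hydroxy-4-[(Z)-oct-2-en-1-yl]cyclopent-2-en-1-one, via hemiketal 10 (not isolated), via dienol-one 11 (not isolated)
Conditions: (R)-3,3'-bis(2,4,6-triisopropylphenyl)-1,1'-binaphthyl-2,2'-diyl N-triflylphosphoramide (10 mol %), H2O (20 equiv), toluene (0.05 M), vigorous stirring, 40 °C
Reagents that add atoms: water, O
Why: Proposed new method: the strong chiral acid ionises 9 to a furfuryl cation, water adds at the octenyl-bearing furan carbon (future C12) to give hemiketal 10, ring opening gives dienol-one 11, and its O-protonated form, a 1,4-dihydroxypentadienyl cation, closes the C8–C12 bond by 4π-conrotatory electrocyclisation before losing a proton to leave the C9 ketone. The closest known reaction types are the racemic oxa-Piancatelli rearrangement of 5-alkyl-2-furylcarbinols to 4-alkyl-4-hydroxycyclopent-2-enones, the aza-Piancatelli rearrangement and the Nazarov cyclisation catalysed by chiral phosphoric acids and N-triflylphosphoramides, and an oxa-Piancatelli rearrangement catalysed by chiral complexes of pentavalent vanadium; asymmetric induction on a primary, 3-chloro, 5-alkyl furfuryl alcohol has not been shown. The one ring that is closed, C8–C9–C10–C11–C12, forms by this electrocyclisation (formally a 5-enolexo aldol of C8 onto the C12 carbonyl), its five carbons being the carbinol carbon and the four furan carbons, so the furan chlorine ends on C10 and the furan oxygen becomes the C9 ketone. The only new stereocentre, C12, is set by the sense of conrotation, which nothing in the achiral substrate biases; the control element is the phosphoramidate anion, held by hydrogen bonds to the C12 and C9 hydroxyls of the cation in a contact ion pair in toluene. The step needs water to attack C12 rather than C8 (attack at C8 merely returns 9), no Friedel–Crafts oligomerisation (both furan α-positions are substituted and the remaining C–H lies next to chlorine) and no cation–olefin or olefin-migration chemistry at the skipped (Z)-alkene (closure onto it would give three- or four-membered rings). The closure should be irreversible under acid because C12 is quaternary and dehydration would give an antiaromatic cyclopentadienone.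

Step 6
Reactants: 13 cyclohepta-1,3-diene
Product: 15 methyl (Z)-7-oxohept-5-enoate, via methoxy hydroperoxide 14 (not isolated)
Conditions: O3 (1.0 equiv), CH2Cl2/MeOH 5:1, NaHCO3, −78 °C; then Ac2O, Et3N, CH2Cl2, 0 °C; used at once
Reagents that add atoms: ozone, [O-][O+]=O; methanol, CO
Why: Criegee ozonolysis with differentiation of the two termini: only one double bond should react because the enal formed is deactivated, the primary ozonide should fragment to the conjugated enal and the alkyl-substituted carbonyl oxide, methanol traps the latter as 14, Ac2O/Et3N dehydrates 14 to the methyl ester, and the remaining olefin keeps the Z geometry of the ring.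

Step 7
Reactants: 12 (S)-2-chloro-4-hydroxy-4-[(Z)-oct-2-en-1-yl]cyclopent-2-en-1-one; 15 methyl (Z)-7-oxohept-5-enoate
Product: 17 methyl (5Z,14Z)-10-chloro-7,12-dihydroxy-9-oxoprosta-5,10,14-trien-1-oate (C12 as in 12, mixture at C7 and C8), via dilithium dianion 16 (not isolated)
Conditions: LiN(iPr)2 (LDA, 2.2 equiv), THF, −78 °C, 12 added to the base; then 15 (1.2 equiv), −78 °C; AcOH in THF, −78 °C
Reagents that add atoms: none
Why: Directed aldol addition: LDA removes the hydroxyl proton and the only enolisable hydrogen (at C8) to give the cross-conjugated dianion 16, which should add 1,2 to the enal at −78 °C faster than retro-aldol opening or olefin isomerisation can occur, the new centres C7 and C8 forming as a mixture that does not matter because both are destroyed in step 8, while C12 is untouched.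

Step 8
Reactants: 17 methyl (5Z,14Z)-10-chloro-7,12-dihydroxy-9-oxoprosta-5,10,14-trien-1-oate
Product: 20 methyl (5Z,7E,12R,14Z)-12-acetoxy-10-chloro-9-oxoprosta-5,7,10,14-tetraen-1-oate, via C7 monoacetate 18 (not isolated), via C12 alcohol 19 (not isolated)
Conditions: Ac2O (6 equiv), Et3N (8 equiv), DMAP (0.5 equiv), CH2Cl2, 0 °C to rt
Reagents that add atoms: acetic anhydride, CC(=O)OC(C)=O
Why: DMAP-catalysed acetylation and E1cB elimination: the secondary C7 hydroxyl is acetylated first (18), loss of acetate through the C8 enolate gives the cross-conjugated dienone 19, in which the 7E geometry (chain anti to the C9 carbonyl) should prevail and any 7Z isomer is removed by chromatography, and the tertiary C12 hydroxyl is then acetylated with retention because its C–O bond is never broken (its loss would give an antiaromatic cyclopentadienone).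

Compound list
1 | 3-bromofuran | Brc1ccoc1 | starting material
2 | 3-lithiofuran | [Li]c1ccoc1 | intermediate
3 | 3-chlorofuran | Clc1ccoc1 | intermediate
4 | 3-chloro-2-lithiofuran | [Li]c1occc1Cl | intermediate
5 | (3-chlorofuran-2-yl)methanol | OCc1occc1Cl | intermediate
6 | (Z)-oct-2-en-1-ol | CCCCC/C=C\CO | starting material
7 | (Z)-1-bromooct-2-ene | CCCCC/C=C\CBr | intermediate
8 | lithium (3-chloro-5-lithiofuran-2-yl)methanolate | [Li]OCc1oc([Li])cc1Cl | intermediate
9 | {3-chloro-5-[(Z)-oct-2-en-1-yl]furan-2-yl}methanol | CCCCC/C=C\Cc1cc(Cl)c(CO)o1 | intermediate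
10 | 4-chloro-5-methylidene-2-[(Z)-oct-2-en-1-yl]-2,5-dihydrofuran-2-ol (hemiketal) | CCCCC/C=C\CC1(O)C=C(Cl)C(=C)O1 | intermediate
11 | (3E,8Z)-3-chloro-2-hydroxytetradeca-1,3,8-trien-5-one (dienol-one; cyclises as its O-protonated form) | C=C(O)/C(Cl)=C\C(=O)C/C=C\CCCCC | intermediate
12 | (S)-2-chloro-4-hydroxy-4-[(Z)-oct-2-en-1-yl]cyclopent-2-en-1-one (same spatial arrangement at C12 as in 20; the descriptor becomes R once C8 is sp2) | CCCCC/C=C\C[C@@]1(O)C=C(Cl)C(=O)C1 | intermediate
13 | cyclohepta-1,3-diene | C1=CC=CCCC1 | starting material
14 | (Z)-7-hydroperoxy-7-methoxyhept-2-enal | COC(OO)CCC/C=C\C=O | intermediate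
15 | methyl (Z)-7-oxohept-5-enoate | COC(=O)CCC/C=C\C=O | intermediate
16 | dilithium alkoxide-dienolate of 12 | CCCCC/C=C\C[C@@]1([O-])C=C(Cl)C([O-])=C1.[Li+].[Li+] | intermediate
17 | methyl (5Z,14Z)-10-chloro-7,12-dihydroxy-9-oxoprosta-5,10,14-trien-1-oate (12S, mixture at C7 and C8) | CCCCC/C=C\C[C@@]1(O)C=C(Cl)C(=O)C1C(O)/C=C\CCCC(=O)OC | intermediate
18 | methyl (5Z,14Z)-7-acetoxy-10-chloro-12-hydroxy-9-oxoprosta-5,10,14-trien-1-oate (12S, mixture at C7 and C8) | CCCCC/C=C\C[C@@]1(O)C=C(Cl)C(=O)C1C(OC(C)=O)/C=C\CCCC(=O)OC | intermediate
19 | methyl (5Z,7E,12R,14Z)-10-chloro-12-hydroxy-9-oxoprosta-5,7,10,14-tetraen-1-oate | CCCCC/C=C\C[C@@]1(O)C=C(Cl)C(=O)/C1=C/C=C\CCCC(=O)OC | intermediate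
20 | methyl (5Z,7E,12R,14Z)-12-acetoxy-10-chloro-9-oxoprosta-5,7,10,14-tetraen-1-oate | CCCCC/C=C\C[C@@]1(OC(C)=O)C=C(Cl)C(=O)/C1=C/C=C\CCCC(=O)OC | target

Total step count: 8. Longest linear sequence: 6 (steps 1, 2, 4, 5, 7, 8).

Steps most likely to fail

First, step 5. Ionisation of the primary, chlorine-deactivated carbinol may be too slow for the chiral acid. Tautomerisation of the hemiketal to the open enedione may compete. Facial discrimination in the conrotatory closure may be weak because the C8 terminus carries no substituent. The fallback uses known chemistry, sets out from 9 and comes back at 12. The racemic oxa-Piancatelli rearrangement is run with Dy(OTf)3 (10 mol %) in t-BuOH/H2O 5:1 at 80 °C and gives the racemic hydroxy enone F1. Lithiated (S)-N,S-dimethyl-S-phenylsulfoximine (2.1 equiv, THF, −78 °C) is added 1,2 to the ketone. The diastereomeric adducts are separated by chromatography, and the adduct derived from the (S)-ketone, the β-hydroxysulfoximine F2, is heated in toluene at reflux. This releases 12 and the sulfoximine. The stereocentre then comes from a resolution instead of from catalysis.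

Second, step 7. The lithium alkoxide may open by retro-aldol reaction, which would racemise C12. The enolate may eliminate, or the enal may isomerise from Z to E under basic conditions. The fallback sets out from 12 and comes back at 17. Silylation with TMSOTf/Et3N (CH2Cl2, 0 °C) converts both the hydroxyl and the ketone into the bis(trimethylsilyl) dienol ether F3, a 5,5-disubstituted cyclopentadiene that cannot shift hydrogen. A Mukaiyama aldol addition to 15 with BF3·OEt2 (CH2Cl2, −78 °C) and a mildly acidic work-up give 17 without any strong base.

Third, step 6. The primary ozonide may fragment in the other direction, and the Z geometry may be lost during the amine-mediated dehydration. The fallback avoids the (Z)-enal, sets out from 12 and comes back at 17. Commercial methyl 7-hydroxyhept-5-ynoate is oxidised with Dess–Martin periodinane to methyl 7-oxohept-5-ynoate F4. Dianion 16 is added to it at −78 °C to give the propargylic aldol F5. Semihydrogenation (H2, Pd/CaCO3 poisoned with Pb(OAc)2, quinoline, EtOAc) then sets the 5Z olefin after the C7–C8 bond has been made.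

Further compounds
F1 | step 5 | rac-2-chloro-4-hydroxy-4-[(Z)-oct-2-en-1-yl]cyclopent-2-en-1-one | CCCCC/C=C\CC1(O)C=C(Cl)C(=O)C1
F2 | step 5 | (4S)-2-chloro-1-{[(S)-N-methyl-S-phenylsulfonimidoyl]methyl}-4-[(Z)-oct-2-en-1-yl]cyclopent-2-ene-1,4-diol (new carbinol centre not assigned) | CCCCC/C=C\C[C@@]1(O)C=C(Cl)C(O)(C[S@@](=O)(=NC)c2ccccc2)C1
F3 | step 7 | (S)-2-chloro-5-[(Z)-oct-2-en-1-yl]-3,5-bis(trimethylsilyloxy)cyclopenta-1,3-diene | CCCCC/C=C\C[C@@]1(O[Si](C)(C)C)C=C(Cl)C(O[Si](C)(C)C)=C1
F4 | step 6 | methyl 7-oxohept-5-ynoate | COC(=O)CCCC#CC=O
F5 | step 6 | methyl (14Z)-10-chloro-7,12-dihydroxy-9-oxoprosta-10,14-dien-5-yn-1-oate (12S, mixture at C7 and C8) | CCCCC/C=C\C[C@@]1(O)C=C(Cl)C(=O)C1C(O)C#CCCCC(=O)OC
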